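## Retrosynthetic overview

1. Target 20 ⇐ ovatodiolide 19: a last-step photochemical Schenck ene reaction (¹O₂) makes the C5–OOH bond, the C4 exocyclic methylene and the C5 stereocentre.
2. 19 ⇐ seco enal/allylboronate 18: one intramolecular anti-allylboration–lactonization forms C1–C14, the 14-membered ring and the trans α-methylene-γ-lactone, with C1 and C14 set under control of C10.
3. 18 ⇐ butenolide alkenyl iodide 11 + bromo allylboronate 16, joined at C3–C4 by Ni-electrocatalytic C(sp2)–C(sp3) coupling.
4. 11 ⇐ (R)-epichlorohydrin (C10, the only purchased stereocentre) + alkenyl iodide 2 (electrochemical epoxide coupling, C11–C12), then phenylthioacetate annulation, alkylation with diiodide 9 and sulfoxide elimination.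
5. Ring order: butenolide → macrocycle and α-methylene lactone together → hydroperoxide last.

Assumption: locants are C1 = ring CH bearing the α-methylene-lactone carbon, C14 = its lactone O–CH partner, C10 = butenolide O–CH, C8=C9 = butenolide alkene, C4=C5 and C12=C13 = ring alkenes; the target SMILES then reads (1R,5R,10R,14S) with a trans-fused α-methylene lactone.

## Route

**Step 1**
Reactants: 1, 1,1-diethoxybut-2-yne (2-butynal diethyl acetal)
Product: 2, (E)-1,1-diethoxy-3-iodobut-2-ene
Conditions: Cp2Zr(H)Cl (1.3 equiv), THF, 25→40 °C; then I2, 0 °C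
Reagents that add atoms: iodine, II
Why: Hydrozirconation–iodination: syn H–Zr addition puts Zr on the less hindered methyl-bearing carbon (equilibrating conditions), and iodinolysis with retention gives the E-iodide.

**Step 2**
Reactants: 2, (E)-1,1-diethoxy-3-iodobut-2-ene; 3, (R)-epichlorohydrin
Product: 4, (2R,4E)-1-chloro-6,6-diethoxy-4-methylhex-4-en-2-ol
Conditions: NiBr2·dme (10 mol%), 4,4'-di-tert-butyl-2,2'-bipyridine (10 mol%), NaI (1.5 equiv), 2,6-lutidinium triflate (1.2 equiv), 3 (2 equiv), DMA, undivided cell, Zn(+)/Ni foam(–), 5 mA, 25 °C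
Reagents that add atoms: none
Why: Proposed new method: a cathode-driven Ni/iodide co-catalysed cross-electrophile coupling of an alkenyl iodide with an epoxide — iodide and the lutidinium acid open 3 at its CH2 to the iodohydrin, Ni(0) adds to 2, Ni(I) abstracts iodine and the primary β-hydroxyalkyl radical is captured by alkenyl–Ni(II), and reductive elimination from Ni(III) forms C11–C12 with retention of E geometry while C–Cl and the untouched carbinol centre (future C10) survive; the closest known reactions are the Ni/NaI-catalysed reductive coupling of epoxides with aryl halides using Mn powder and Ni-electrocatalytic alkenyl halide–alkyl halide cross-electrophile coupling.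

**Step 3**
Reactants: 4, (2R,4E)-1-chloro-6,6-diethoxy-4-methylhex-4-en-2-ol; 5, (phenylthio)acetic acid
Product: 6, (5R)-5-[(2E)-4,4-diethoxy-2-methylbut-2-en-1-yl]-3-(phenylsulfanyl)oxolan-2-one (C3 epimers)
Conditions: 4, NaH, THF, 0→25 °C (terminal epoxide in situ); add to 5/LDA (2 equiv per 5), THF, 0→45 °C; then EDCI, DMAP (cat.), CH2Cl2
Reagents that add atoms: none
Why: Dianion epoxide alkylation–lactonization: the chlorohydrin closes to the (R)-epoxide, the phenylthioacetate dianion opens it at CH2 (forming C8–C9, stereocentre untouched), and carbodiimide closure gives the lactone; the C3 centre is irrelevant because it is destroyed in step 7.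

**Step 4**
Reactants: 7, pent-3-yn-1-ol
Product: 8, (E)-4-iodopent-3-en-1-ol
Conditions: Cp2Zr(H)Cl (2.3 equiv), THF, 25→40 °C; then I2, 0 °C
Reagents that add atoms: iodine, II
Why: Hydrozirconation–iodination as in step 1: Zr settles next to the methyl group and syn addition with retentive iodinolysis gives the E-vinyl iodide.

**Step 5**
Reactants: 8, (E)-4-iodopent-3-en-1-ol
Product: 9, (E)-2,5-diiodopent-2-ene
Conditions: I2, PPh3, imidazole, CH2Cl2, 0 °C
Reagents that add atoms: iodine, II
Why: Appel iodination of the primary alcohol; the vinyl iodide is inert.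

**Step 6**
Reactants: 6, α-phenylthio lactone; 9, (E)-2,5-diiodopent-2-ene
Product: 10, (5R)-5-[(2E)-4,4-diethoxy-2-methylbut-2-en-1-yl]-3-[(3E)-4-iodopent-3-en-1-yl]-3-(phenylsulfanyl)oxolan-2-one
Conditions: LDA (1.1 equiv), THF–DMPU, –78 °C; 9 (1.3 equiv), –78→–20 °C
Reagents that add atoms: none
Why: Alkylation of the sulfur-stabilised lactone enolate: SN2 at the primary iodide forms C7–C8, while the vinyl iodide, acetal and the C10 centre (not α to the carbonyl) are unaffected.

**Step 7**
Reactants: 10, alkylated α-phenylthio lactone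
Product: 11, (5R)-5-[(2E)-4,4-diethoxy-2-methylbut-2-en-1-yl]-3-[(3E)-4-iodopent-3-en-1-yl]furan-2(5H)-one
Conditions: mCPBA (1.0 equiv), NaHCO3, CH2Cl2, –78 °C; then PhMe, CaCO3, 110 °C
Reagents that add atoms: none
Why: Sulfide oxidation then thermal syn-sulfoxide elimination: the sulfide is oxidised far faster than the deactivated alkenes (allylic acetal, vinyl iodide), and elimination toward the ring CH2 gives the conjugated endocyclic butenolide.

**Step 8**
Reactants: 12, 4-bromobut-1-yne; 13, methyl chloroformate
Product: 14, methyl 5-bromopent-2-ynoate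
Conditions: LDA, THF, –78 °C; then 13, –78→0 °C
Reagents that add atoms: none
Why: Acetylide C-acylation; deprotonation of the terminal alkyne at –78 °C outpaces E2 of the bromide.

**Step 9**
Reactants: 14, methyl 5-bromopent-2-ynoate; 15, 2-(iodomethyl)-4,4,5,5-tetramethyl-1,3,2-dioxaborolane
Product: 16, methyl (2Z)-5-bromo-2-[(4,4,5,5-tetramethyl-1,3,2-dioxaborolan-2-yl)methyl]pent-2-enoate
Conditions: DIBAL-H, HMPA, THF, 0 °C; then 15, 0→25 °C
Reagents that add atoms: none
Why: Conjugate syn-hydroalumination of the ynoate (H to C-β, Al to C-α) and alkylation of the α-alanyl enoate with retention place CH2B trans to the chain (chain cis to the ester), which is the E-crotyl-type geometry needed for anti addition in step 12.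

**Step 10**
Reactants: 11, butenolide alkenyl iodide; 16, bromo allylboronate
Product: 17, methyl (2Z,6E)-9-{(5R)-5-[(2E)-4,4-diethoxy-2-methylbut-2-en-1-yl]-2-oxo-2,5-dihydrofuran-3-yl}-6-methyl-2-[(4,4,5,5-tetramethyl-1,3,2-dioxaborolan-2-yl)methyl]nona-2,6-dienoate
Conditions: NiBr2·dme (10 mol%), 4,4'-di-tert-butyl-2,2'-bipyridine (12 mol%), NaI (0.5 equiv), 16 (1.5 equiv), DMA, undivided cell, Zn(+)/Ni foam(–), 5 mA, 25 °C
Reagents that add atoms: none
Why: Ni-electrocatalytic reductive cross-electrophile coupling (alkenyl–Ni(II) captures the primary alkyl radical) forms C3–C4 with retention of the E alkene; the base-free conditions leave the allyl-Bpin, acetal and butenolide intact.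

**Step 11**
Reactants: 17, coupled acetal
Product: 18, methyl (2Z,6E)-6-methyl-9-{(5R)-5-[(2E)-2-methyl-4-oxobut-2-en-1-yl]-2-oxo-2,5-dihydrofuran-3-yl}-2-[(4,4,5,5-tetramethyl-1,3,2-dioxaborolan-2-yl)methyl]nona-2,6-dienoate
Conditions: PPTS (0.2 equiv), acetone–H2O (10:1), 25 °C; crude used directly
Reagents that add atoms: water, O
Why: Mild acetal hydrolysis releases the E-enal; the ester-deactivated allylboronate does not react at 25 °C.

**Step 12**
Reactants: 18, seco enal allylboronate
Product: 19, ovatodiolide, the (1R,10R,14S) macrocycle with E C4=C5 and C12=C13 alkenes, C8–C10 butenolide and trans-fused C1/C14 α-methylene-γ-lactone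
Conditions: PhMe (1 mM), 85 °C, 48 h; then p-TsOH·H2O (10 mol%), 25 °C
Reagents that add atoms: none
Why: Intramolecular allylboration through a closed chair transition state: the E-enal and E-crotyl-type boronate give the anti homoallylic borate, which lactonizes (loss of MeO–Bpin) to the trans lactone, and the C10 centre in the rigidified tether (butenolide plus E C12=C13) is expected to select the aldehyde face giving 14S,1R.

**Step 13**
Reactants: 19, ovatodiolide
Product: 20, 4-methylene-5β-hydroperoxyovatodiolide, (1R,5R,10R,14S)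
Conditions: O2, tetraphenylporphyrin (1 mol%), CH2Cl2, –20 °C, white LED, to about 70% conversion; chromatography at ≤0 °C
Reagents that add atoms: dioxygen, O=O
Why: Schenck ene reaction: ¹O₂ attacks the electron-rich C4=C5 (C12=C13 is deactivated by the allylic lactone oxygen; the conjugated alkenes are inert) from the exposed outer face, and abstracts a methyl hydrogen on the crowded cis side, giving the 5R hydroperoxide and the exocyclic methylene; the C4-hydroperoxy-Δ5 regioisomer is separated.

## Compound list

1 | 1,1-diethoxybut-2-yne | CC#CC(OCC)OCC | starting material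
2 | (E)-1,1-diethoxy-3-iodobut-2-ene | C/C(I)=C\C(OCC)OCC | intermediate
3 | (R)-epichlorohydrin | ClC[C@H]1CO1 | starting material
4 | (2R,4E)-1-chloro-6,6-diethoxy-4-methylhex-4-en-2-ol | ClC[C@H](O)C/C(C)=C/C(OCC)OCC | intermediate
5 | (phenylthio)acetic acid | OC(=O)CSc1ccccc1 | starting material
6 | (5R)-5-[(2E)-4,4-diethoxy-2-methylbut-2-en-1-yl]-3-(phenylsulfanyl)oxolan-2-one | O=C1O[C@H](C/C(C)=C/C(OCC)OCC)CC1Sc1ccccc1 | intermediate
7 | pent-3-yn-1-ol | CC#CCCO | starting material
8 | (E)-4-iodopent-3-en-1-ol | C/C(I)=C\CCO | intermediate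
9 | (E)-2,5-diiodopent-2-ene | C/C(I)=C\CCI | intermediate
10 | (5R)-5-[(2E)-4,4-diethoxy-2-methylbut-2-en-1-yl]-3-[(3E)-4-iodopent-3-en-1-yl]-3-(phenylsulfanyl)oxolan-2-one | O=C1O[C@H](C/C(C)=C/C(OCC)OCC)CC1(CC/C=C(\C)I)Sc1ccccc1 | intermediate
11 | (5R)-5-[(2E)-4,4-diethoxy-2-methylbut-2-en-1-yl]-3-[(3E)-4-iodopent-3-en-1-yl]furan-2(5H)-one | O=C1O[C@H](C/C(C)=C/C(OCC)OCC)C=C1CC/C=C(\C)I | intermediate
12 | 4-bromobut-1-yne | C#CCCBr | starting material
13 | methyl chloroformate | COC(=O)Cl | starting material
14 | methyl 5-bromopent-2-ynoate | COC(=O)C#CCCBr | intermediate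
15 | 2-(iodomethyl)-4,4,5,5-tetramethyl-1,3,2-dioxaborolane | ICB1OC(C)(C)C(C)(C)O1 | starting material
16 | methyl (2Z)-5-bromo-2-[(pinacolatoboryl)methyl]pent-2-enoate | BrCC/C=C(\C(=O)OC)CB1OC(C)(C)C(C)(C)O1 | intermediate
17 | methyl (2Z,6E)-9-{(5R)-5-[(2E)-4,4-diethoxy-2-methylbut-2-en-1-yl]-2-oxo-2,5-dihydrofuran-3-yl}-6-methyl-2-[(pinacolatoboryl)methyl]nona-2,6-dienoate | O=C1O[C@H](C/C(C)=C/C(OCC)OCC)C=C1CC/C=C(\C)CC/C=C(\C(=O)OC)CB1OC(C)(C)C(C)(C)O1 | intermediate
18 | methyl (2Z,6E)-6-methyl-9-{(5R)-5-[(2E)-2-methyl-4-oxobut-2-en-1-yl]-2-oxo-2,5-dihydrofuran-3-yl}-2-[(pinacolatoboryl)methyl]nona-2,6-dienoate | O=C1O[C@H](C/C(C)=C/C=O)C=C1CC/C=C(\C)CC/C=C(\C(=O)OC)CB1OC(C)(C)C(C)(C)O1 | intermediate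
19 | ovatodiolide, (1R,10R,14S) | C=C1C(=O)O[C@H]2/C=C(\C)C[C@@H]3C=C(CC/C=C(\C)CC[C@H]12)C(=O)O3 | intermediate
20 | 4-methylene-5β-hydroperoxyovatodiolide, (1R,5R,10R,14S) | C=C1C(=O)O[C@H]2/C=C(\C)C[C@@H]3C=C(CC[C@@H](OO)C(=C)CC[C@H]12)C(=O)O3 | target

## Summary

Total steps: 13.
Longest linear sequence: 9 (steps 1, 2, 3, 6, 7, 10, 11, 12, 13); side branches are steps 4–5 and 8–9.

Three steps most likely to fail:

- **Step 2 (proposed new electrochemical epoxide–alkenyl iodide coupling).** Risks are proton reduction at the cathode, alkenyl homocoupling and halide scrambling of the epihalohydrin. Fallback (known chemistry): I/Li exchange on 2 (t-BuLi, –78 °C), transmetalation with MgBr2·OEt2 and CuI-catalysed opening of (R)-epichlorohydrin at CH2, the classical alkenyl Grignard/cuprate epoxide opening, giving the same chlorohydrin 4.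
- **Step 12 (macrocyclizing allylboration).** The anti/trans outcome is reliable, but the face selectivity relative to C10 and the competition with oligomerization are not proven. Fallback: reverse the order of the two unions. Hydrolyse 11 to its enal, run the anti-allylboration–lactonization with 16 intermolecularly (trans lactone; the two C10 diastereomers are separated), then close the ring at C3–C4 by intramolecular Ni-catalysed alkenyl iodide/alkyl bromide reductive coupling.
- **Step 13 (Schenck ene).** Hydrogen abstraction from C6 gives the tertiary C4-hydroperoxide regioisomer, and over-oxidation at C12=C13 is possible. Fallback: install oxygen stepwise. Epoxidize C4=C5 with mCPBA from the open face, isomerize the epoxide to the 4-methylene-5-ol with an aluminium amide (Et2Al–TMP), invert C5 by oxidation and Luche reduction, then displace the derived mesylate with a hydroperoxide nucleophile (2-methoxyprop-2-yl hydroperoxide, then mild acid) with inversion to the 5R hydroperoxide.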